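The route rests on cutting the acyl–alkenyl bond C5'–C6' of the side chain (numbered C1' at the benzylic carbon to C10' at the pyranone ring). A base-free Stille acylation joins acid chloride C1'–C5', carrying the benzene ring, to an (E)-alkenylstannane C6'–C10', carrying the finished (S)-pyranone ring. In one operation it makes the ketone between both alkenes and transfers the C6'=C7' geometry, fixed earlier by syn-carboalumination of an alkyne. The feature exploited is the allyl alkenyl ketone C4'H2–C5'(=O)–C6'H=C7': neutral palladium catalysis spares the doubly activated C4' methylene, so the C2'=C3' alkene stays out of conjugation.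

Key step: step 12

Step 1
Reactants: 1 4-methoxy-3-methylphenol
Product: 2 triisopropyl(4-methoxy-3-methylphenoxy)silane
Conditions: TIPSCl, imidazole, DMF, rt
Reagents that add atoms: triisopropylsilyl chloride, CC(C)[Si](Cl)(C(C)C)C(C)C
Why: Silylation of a phenol, in which imidazole activates the silyl chloride and takes up HCl, and the bulky silyl ether will later keep lithiation away from its own ortho positions.

Step 2
Reactants: 3 S-phenyl thioacetate; 4 methyl vinyl ketone
Product: 6 rac-4-ethenyl-4-methyloxetan-2-one, via lithium 1-(phenylsulfanyl)ethenolate 5 (not isolated)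
Conditions: LiN(iPr)2, THF, −78 °C; then 4, −78 to 0 °C; aq. NH4Cl
Reagents that add atoms: none
Why: β-Lactone synthesis from a thiol ester enolate, in which 1,2-aldol addition to the ketone carbonyl at −78 °C is followed on warming by lactonisation with loss of thiophenolate, and the new stereocentre is left racemic because step 3 erases it.

Step 3
Reactants: 2 triisopropyl(4-methoxy-3-methylphenoxy)silane; 6 rac-4-ethenyl-4-methyloxetan-2-one
Product: 9 (E)-5-[2-methoxy-3-methyl-5-(triisopropylsilyloxy)phenyl]-3-methylpent-3-enoic acid, via aryllithium 7 (not isolated), via arylmagnesium bromide 8 (not isolated)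
Conditions: sec-butyllithium, TMEDA, Et2O, −78 to 0 °C; MgBr2·OEt2; then 6, CuI (10 mol %), THF–Me2S, −30 to 0 °C; aq. HCl
Reagents that add atoms: none
Why: Directed ortho-metalation followed by a copper-catalysed SN2' ring opening of the β-vinyl β-lactone, in which the methoxy group directs lithiation to its only free ortho position and the arylcopper species attacks the vinyl terminus anti to the departing carboxylate, which should favour the (E)-trisubstituted alkene as is typical of 2-methyl-2-vinyl strained oxacycles.

Step 4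
Reactants: 10 pent-4-yn-1-ol
Product: 12 (E)-5-iodo-4-methylpent-4-en-1-ol, via (E)-alkenylalane 11 (not isolated)
Conditions: Me3Al, Cp2ZrCl2 (25 mol %), CH2Cl2, 0 °C to rt; then I2, THF, −30 to 0 °C; aq. K2CO3
Reagents that add atoms: trimethylaluminium, C[Al](C)C; iodine, II
Why: Zirconium-catalysed carboalumination (Negishi carboalumination) followed by iodinolysis, in which methyl and aluminium add syn across the alkyne with aluminium at the terminal carbon and iodine replaces aluminium with retention, so that methyl and iodine end up cis in the (E)-alkenyl iodide.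

Step 5
Reactants: 12 (E)-5-iodo-4-methylpent-4-en-1-ol
Product: 13 (E)-1,5-diiodo-2-methylpent-1-ene
Conditions: I2, PPh3, imidazole, CH2Cl2, 0 °C to rt
Reagents that add atoms: iodine, II
Why: Appel reaction, in which the primary alcohol is activated as an alkoxyphosphonium ion and displaced by iodide while the alkenyl iodide is inert.

Step 6
Reactants: 14 (R)-lactic acid; 15 pivalaldehyde
Product: 16 (2R,5R)-2-tert-butyl-5-methyl-1,3-dioxolan-4-one
Conditions: p-TsOH (cat.), pentane, reflux with azeotropic removal of water; crystallisation from pentane at −78 °C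
Reagents that add atoms: none
Why: Acid-catalysed acetalisation, in which C5 comes from the chiral pool and the new acetal centre C2 is set under thermodynamic control in favour of the cis isomer, which crystallisation should free from the trans isomer.

Step 7
Reactants: 16 (2R,5R)-2-tert-butyl-5-methyl-1,3-dioxolan-4-one; 13 (E)-1,5-diiodo-2-methylpent-1-ene
Product: 18 (2R,5S)-2-tert-butyl-5-[(E)-5-iodo-4-methylpent-4-en-1-yl]-5-methyl-1,3-dioxolan-4-one, via lithium dioxolanone enolate 17 (not isolated)
Conditions: LiN(iPr)2, THF, −78 °C; then 13, DMPU, −78 to −30 °C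
Reagents that add atoms: none
Why: Enolate alkylation with self-regeneration of the stereocentre, in which the primary iodide enters the planar enolate on the face opposite the tert-butyl group at C2, so that the acetal centre sets the new quaternary centre C5 as (S) while the alkenyl iodide does not react.

Step 8
Reactants: 18 (2R,5S)-2-tert-butyl-5-[(E)-5-iodo-4-methylpent-4-en-1-yl]-5-methyl-1,3-dioxolan-4-one; 19 4-bromo-2-methylbut-1-ene
Product: 21 (6S,10E)-6-hydroxy-11-iodo-2,6,10-trimethylundeca-1,10-dien-5-one, via (3-methylbut-3-en-1-yl)magnesium bromide 20 (not isolated)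
Conditions: 19, Mg, THF, rt; then 18, THF, −78 °C; aq. NH4Cl at −78 °C
Reagents that add atoms: none
Why: Grignard addition to the lactone-type carbonyl (acyl substitution), in which the magnesium hemiketal should persist at −78 °C and collapse only on quenching, with loss of pivalaldehyde, to the α-hydroxy ketone, so that a second addition is avoided and the quaternary centre is untouched.

Step 9
Reactants: 21 (6S,10E)-6-hydroxy-11-iodo-2,6,10-trimethylundeca-1,10-dien-5-one
Product: 22 (S)-2-[(E)-5-iodo-4-methylpent-4-en-1-yl]-2,6,6-trimethyloxan-3-one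
Conditions: TfOH (5 mol %), CH2Cl2, 0 °C
Reagents that add atoms: none
Why: Acid-catalysed intramolecular hydroalkoxylation (6-exo-trig), in which Markovnikov protonation of the 1,1-disubstituted alkene gives a tertiary cation that the tertiary hydroxyl group traps, without touching the stereocentre or the less basic alkenyl iodide.

Step 10
Reactants: 22 (S)-2-[(E)-5-iodo-4-methylpent-4-en-1-yl]-2,6,6-trimethyloxan-3-one
Product: 23 (S)-2-[(E)-5-iodo-4-methylpent-4-en-1-yl]-2,6,6-trimethyl-2H-pyran-3(6H)-one
Conditions: IBX, 4-methoxypyridine N-oxide, DMSO, rt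
Reagents that add atoms: none
Why: IBX dehydrogenation of a ketone to an enone, which can only give the C4=C5 enone because the C4 methylene is the single enolisable position and C6 is quaternary.

Step 11
Reactants: 23 (S)-2-[(E)-5-iodo-4-methylpent-4-en-1-yl]-2,6,6-trimethyl-2H-pyran-3(6H)-one
Product: 24 (S)-2,6,6-trimethyl-2-[(E)-4-methyl-5-(trimethylstannyl)pent-4-en-1-yl]-2H-pyran-3(6H)-one
Conditions: (Me3Sn)2, Pd(PPh3)4 (5 mol %), toluene, 80 °C
Reagents that add atoms: hexamethylditin, C[Sn](C)(C)[Sn](C)(C)C
Why: Palladium-catalysed stannylation of an alkenyl iodide with a distannane, in which oxidative addition to zerovalent palladium, transmetalation and reductive elimination replace iodine by tin with retention of the (E)-geometry under neutral conditions that the enone tolerates.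

Step 12
Reactants: 9 (E)-5-[2-methoxy-3-methyl-5-(triisopropylsilyloxy)phenyl]-3-methylpent-3-enoic acid; 24 (S)-2,6,6-trimethyl-2-[(E)-4-methyl-5-(trimethylstannyl)pent-4-en-1-yl]-2H-pyran-3(6H)-one
Product: 26 (S)-2-[(4E,8E)-10-[2-methoxy-3-methyl-5-(triisopropylsilyloxy)phenyl]-4,8-dimethyl-6-oxodeca-4,8-dien-1-yl]-2,6,6-trimethyl-2H-pyran-3(6H)-one, via acid chloride 25 (not isolated)
Conditions: 1-chloro-N,N,2-trimethylprop-1-en-1-amine, CH2Cl2, 0 °C to rt; then 24, Pd2(dba)3 (2.5 mol %), P(2-furyl)3 (10 mol %), CO (1 atm), THF, 45 °C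
Reagents that add atoms: none
Why: Stille acylation: zerovalent palladium inserts into the C–Cl bond of 25 to give an acylpalladium chloride, the alkenyl group of 24 is transferred from tin with retention of the C6'=C7' geometry, and reductive elimination forms the C5'–C6' bond. The closest known reaction type is the palladium-catalysed coupling of acid chlorides with alkenylstannanes to give enones. No ring is closed and no stereocentre is formed; the (S)-centre at C2 of the pyranone ring and both alkene geometries are only carried through. The step needs ketone formation to win over decarbonylation of the β,γ-unsaturated acylpalladium to an allylpalladium species, which the CO atmosphere and the fast transmetalation with tri(2-furyl)phosphine should secure. It also needs the C2'=C3' alkene to stay out of conjugation and the pyranone enone to stay untouched, which the absence of any base, the mild temperature and the neutral chloroenamine activation of the acid should secure.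

Step 13
Reactants: 26 (S)-2-[(4E,8E)-10-[2-methoxy-3-methyl-5-(triisopropylsilyloxy)phenyl]-4,8-dimethyl-6-oxodeca-4,8-dien-1-yl]-2,6,6-trimethyl-2H-pyran-3(6H)-one
Product: 27 (S)-2-[(4E,8E)-10-(5-hydroxy-2-methoxy-3-methylphenyl)-4,8-dimethyl-6-oxodeca-4,8-dien-1-yl]-2,6,6-trimethyl-2H-pyran-3(6H)-one
Conditions: HF·pyridine, pyridine, THF, 0 °C to rt
Reagents that add atoms: none
Why: Fluoride-mediated cleavage of an aryl silyl ether, in which buffered HF·pyridine removes the triisopropylsilyl group without base, so that the acidic C4' methylene is not enolised and neither alkene migrates.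

Compound list

1 | 4-methoxy-3-methylphenol | COc1ccc(O)cc1C | starting material
2 | triisopropyl(4-methoxy-3-methylphenoxy)silane | COc1ccc(O[Si](C(C)C)(C(C)C)C(C)C)cc1C | intermediate
3 | S-phenyl thioacetate | CC(=O)Sc1ccccc1 | starting material
4 | methyl vinyl ketone (but-3-en-2-one) | CC(=O)C=C | starting material
5 | lithium 1-(phenylsulfanyl)ethenolate | [Li]OC(=C)Sc1ccccc1 | intermediate
6 | rac-4-ethenyl-4-methyloxetan-2-one | CC1(C=C)CC(=O)O1 | intermediate
7 | [2-methoxy-3-methyl-5-(triisopropylsilyloxy)phenyl]lithium | [Li]c1cc(O[Si](C(C)C)(C(C)C)C(C)C)cc(C)c1OC | intermediate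
8 | [2-methoxy-3-methyl-5-(triisopropylsilyloxy)phenyl]magnesium bromide | Br[Mg]c1cc(O[Si](C(C)C)(C(C)C)C(C)C)cc(C)c1OC | intermediate
9 | (E)-5-[2-methoxy-3-methyl-5-(triisopropylsilyloxy)phenyl]-3-methylpent-3-enoic acid | COc1c(C)cc(O[Si](C(C)C)(C(C)C)C(C)C)cc1C/C=C(\C)CC(=O)O | intermediate
10 | pent-4-yn-1-ol | C#CCCCO | starting material
11 | dimethylaluminium (E)-5-(dimethylalumanyl)-4-methylpent-4-en-1-olate | C[Al](C)/C=C(\C)CCCO[Al](C)C | intermediate
12 | (E)-5-iodo-4-methylpent-4-en-1-ol | OCCC/C(C)=C/I | intermediate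
13 | (E)-1,5-diiodo-2-methylpent-1-ene | ICCC/C(C)=C/I | intermediate
14 | (R)-lactic acid | C[C@@H](O)C(=O)O | starting material
15 | pivalaldehyde (2,2-dimethylpropanal) | CC(C)(C)C=O | starting material
16 | (2R,5R)-2-tert-butyl-5-methyl-1,3-dioxolan-4-one (cis) | C[C@H]1O[C@@H](C(C)(C)C)OC1=O | intermediate
17 | lithium (R)-2-tert-butyl-5-methyl-1,3-dioxol-4-olate | CC1=C(O[Li])O[C@H](C(C)(C)C)O1 | intermediate
18 | (2R,5S)-2-tert-butyl-5-[(E)-5-iodo-4-methylpent-4-en-1-yl]-5-methyl-1,3-dioxolan-4-one | C[C@@]1(CCC/C(C)=C/I)O[C@@H](C(C)(C)C)OC1=O | intermediate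
19 | 4-bromo-2-methylbut-1-ene | C=C(C)CCBr | starting material
20 | (3-methylbut-3-en-1-yl)magnesium bromide | C=C(C)CC[Mg]Br | intermediate
21 | (6S,10E)-6-hydroxy-11-iodo-2,6,10-trimethylundeca-1,10-dien-5-one | C=C(C)CCC(=O)[C@@](C)(O)CCC/C(C)=C/I | intermediate
22 | (S)-2-[(E)-5-iodo-4-methylpent-4-en-1-yl]-2,6,6-trimethyloxan-3-one | C[C@@]1(CCC/C(C)=C/I)OC(C)(C)CCC1=O | intermediate
23 | (S)-2-[(E)-5-iodo-4-methylpent-4-en-1-yl]-2,6,6-trimethyl-2H-pyran-3(6H)-one | C[C@@]1(CCC/C(C)=C/I)OC(C)(C)C=CC1=O | intermediate
24 | (S)-2,6,6-trimethyl-2-[(E)-4-methyl-5-(trimethylstannyl)pent-4-en-1-yl]-2H-pyran-3(6H)-one | C[C@@]1(CCC/C(C)=C/[Sn](C)(C)C)OC(C)(C)C=CC1=O | intermediate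
25 | (E)-5-[2-methoxy-3-methyl-5-(triisopropylsilyloxy)phenyl]-3-methylpent-3-enoyl chloride | COc1c(C)cc(O[Si](C(C)C)(C(C)C)C(C)C)cc1C/C=C(\C)CC(=O)Cl | intermediate
26 | (S)-2-[(4E,8E)-10-[2-methoxy-3-methyl-5-(triisopropylsilyloxy)phenyl]-4,8-dimethyl-6-oxodeca-4,8-dien-1-yl]-2,6,6-trimethyl-2H-pyran-3(6H)-one | COc1c(C)cc(O[Si](C(C)C)(C(C)C)C(C)C)cc1C/C=C(\C)CC(=O)/C=C(\C)CCC[C@]1(C)OC(C)(C)C=CC1=O | intermediate
27 | (S)-2-[(4E,8E)-10-(5-hydroxy-2-methoxy-3-methylphenyl)-4,8-dimethyl-6-oxodeca-4,8-dien-1-yl]-2,6,6-trimethyl-2H-pyran-3(6H)-one | COc1c(C)cc(O)cc1C/C=C(\C)CC(=O)/C=C(\C)CCC[C@]1(C)OC(C)(C)C=CC1=O | target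

Total step count: 13 steps.
Longest linear sequence: 9 steps (10 → 12 → 13 → 18 → 21 → 22 → 23 → 24 → 26 → 27; steps 4, 5, 7, 8, 9, 10, 11, 12, 13).

Steps most likely to fail

1. Step 12. The acylpalladium intermediate may lose CO to an allylpalladium species and couple without the carbonyl group, or the C2'=C3' alkene may migrate into conjugation during the coupling. The fallback sets out from 9 and from iodide 23 (taken before step 11) and comes back at 26. Acid 9 would be converted into chloride 25 as in step 12 and reduced with LiAlH(OtBu)3 (THF, −78 °C) to (E)-5-[2-methoxy-3-methyl-5-(triisopropylsilyloxy)phenyl]-3-methylpent-3-enal F1. A Nozaki–Hiyama–Kishi reaction of F1 with 23 (CrCl2, NiCl2 cat., DMSO, rt) should proceed through the alkenylchromium dichloride F2, which adds only to the aldehyde, and give the dienol F3 as a mixture of epimers at the new carbinol carbon C5'. Dess–Martin oxidation (NaHCO3, CH2Cl2, 0 °C) of F3 would remove that centre and give 26, without any acylpalladium species on the way.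

2. Step 8. The tetrahedral adduct may collapse before the quench, so that the ketone is exposed to the Grignard reagent and a second addition takes place. The fallback sets out from 18 and comes back at 21. Compound 18 would be opened with MeNH(OMe)·HCl and isopropylmagnesium chloride (THF, −20 °C), with loss of pivalaldehyde, to the Weinreb amide (2S,6E)-2-hydroxy-7-iodo-N-methoxy-N,2,6-trimethylhept-6-enamide F4. Weinreb ketone synthesis with 20 (excess, THF, 0 °C), whose chelated adduct cannot collapse before the quench, should then give 21.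

3. Step 3. The aryl nucleophile may attack the lactone carbonyl instead of the vinyl terminus, or the SN2' opening may proceed with poor control of the alkene geometry. The fallback sets out from 2 (through 7 and 8 as in step 3) and comes back at 9; lactone 6 and step 2 are then not needed. Arylmagnesium bromide 8 would be added with CuI catalysis (THF, −30 °C) to commercial 2-methyl-2-vinyloxirane, an SN2' partner without an acyl group, to give (E)-4-[2-methoxy-3-methyl-5-(triisopropylsilyloxy)phenyl]-2-methylbut-2-en-1-ol F5. Methyl chloroformate and pyridine (CH2Cl2, 0 °C) would give the allylic methyl carbonate F6. Decarboxylative carbonylation (Pd(OAc)2, PPh3, CO 10 bar, toluene, 50 °C) would then give the methyl ester F7, and Me3SnOH (1,2-dichloroethane, 70 °C) would give acid 9 without a base strong enough to move the alkene.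

Further compounds

F1 | step 12 | (E)-5-[2-methoxy-3-methyl-5-(triisopropylsilyloxy)phenyl]-3-methylpent-3-enal | COc1c(C)cc(O[Si](C(C)C)(C(C)C)C(C)C)cc1C/C=C(\C)CC=O
F2 | step 12 | (S)-2-[(E)-5-(dichlorochromio)-4-methylpent-4-en-1-yl]-2,6,6-trimethyl-2H-pyran-3(6H)-one (alkenylchromium dichloride of trivalent chromium, not isolated) | C[C@@]1(CCC/C(C)=C/[Cr](Cl)Cl)OC(C)(C)C=CC1=O
F3 | step 12 | (S)-2-[(4E,8E)-6-hydroxy-10-[2-methoxy-3-methyl-5-(triisopropylsilyloxy)phenyl]-4,8-dimethyldeca-4,8-dien-1-yl]-2,6,6-trimethyl-2H-pyran-3(6H)-one (both epimers at the carbinol carbon) | COc1c(C)cc(O[Si](C(C)C)(C(C)C)C(C)C)cc1C/C=C(\C)CC(O)/C=C(\C)CCC[C@]1(C)OC(C)(C)C=CC1=O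
F4 | step 8 | (2S,6E)-2-hydroxy-7-iodo-N-methoxy-N,2,6-trimethylhept-6-enamide | CON(C)C(=O)[C@@](C)(O)CCC/C(C)=C/I
F5 | step 3 | (E)-4-[2-methoxy-3-methyl-5-(triisopropylsilyloxy)phenyl]-2-methylbut-2-en-1-ol | COc1c(C)cc(O[Si](C(C)C)(C(C)C)C(C)C)cc1C/C=C(\C)CO
F6 | step 3 | (E)-4-[2-methoxy-3-methyl-5-(triisopropylsilyloxy)phenyl]-2-methylbut-2-en-1-yl methyl carbonate | COc1c(C)cc(O[Si](C(C)C)(C(C)C)C(C)C)cc1C/C=C(\C)COC(=O)OC
F7 | step 3 | methyl (E)-5-[2-methoxy-3-methyl-5-(triisopropylsilyloxy)phenyl]-3-methylpent-3-enoate | COc1c(C)cc(O[Si](C(C)C)(C(C)C)C(C)C)cc1C/C=C(\C)CC(=O)OC
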